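The vessel is closed, stirred and isothermal, and you have followed this very flask to 8.00 h.

- dusk: starting complex 22 mM; incoming ligand 3 equiv; the very flask that is asked about, followed so far
- flask: starting complex 22 mM; incoming ligand 3.00 equiv; time 40 h

dusk run (percent of the starting complex charged)

| time / h | complex with two exchanged / % | complex with one exchanged / % |
|---|---|---|
| 0.417 | 18.9 | 22.7 |
| 1.33 | 36.1 | 10.6 |
| 2.50 | 40.8 | 5.7 |
| 3.00 | 43.3 | 4.6 |
| 5.00 | 45.0 | 1.3 |
| 6.00 | 45.1 | 1.4 |
| 8.00 | 42.7 | 2.1 |

(scatter of a reading: 1 percentage point)



- equivalents of incoming ligand to starting complex, everything else as given, that leave most complex with two exchanged at 40 h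
- the amount of complex with two exchanged then, in percent of the starting complex charged
- the amount of complex with two exchanged with the amounts as given

Follow one molecule up the ladder. The complex with two exchanged, the wanted one, costs two incoming ligands, so I carry the ligand budget b, the equivalents e of incoming ligand charged over the two that the wanted complex takes:

b = e/2 = 1.50

Below one, incoming ligand is the limiting reagent for the wanted complex. Above one, the surplus can go further.

First rung: complex with one exchanged reads as a half-life of about 0.831 h between the first two readings.

Next rung: at 5.00 h, the two complexes read leave 53.7 % unseen. With b above one, I take most of it to be complex with three exchanged. This is my judgement.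

Last rung: complex with two exchanged droops by 2.4 percentage points from 6.00 h to 8.00 h, against a scatter of 1 point. That is a weak reading of the chance per hour of moving on:

d = 0.0273 h⁻¹

As a half-life that is 25.4 h, longer than the first rung. If d holds, the chance of staying until 40 h is 41.7 %, so I expect 17.8 % in this flask. I would charge for b = 1, that is 2 equiv, and hope to hold about the 45.1 % read at 6.00 h in this flask.

The forecast says 3.5 equiv as the best charge, holding 34 %, and 32 % for the flask as given, reasoning that “more ligand should raise the plateau”. Its figure for this flask stands above mine.

The simulation gives 1.95 equiv as the best charge, holding 45.6 %, and 14.8 % for the flask as given.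

    starting complex + incoming ligand ⇌ leaving ligand + complex with one exchanged (K = 0.842, k = 31.8 M⁻¹ h⁻¹)
    complex with one exchanged + incoming ligand ⇌ leaving ligand + complex with two exchanged (K = 84.0, k = 58.6 M⁻¹ h⁻¹)
    complex with two exchanged + incoming ligand ⇌ leaving ligand + complex with three exchanged (K = 1.09, k = 30.9 M⁻¹ h⁻¹)
    leaving ligand → by-product carried off (k = 0.235 h⁻¹)
    complex with one exchanged ⇌ isomer of the product (K = 1.70, k = 0.167 h⁻¹)

That best charge means b = 0.975. At 40 h the flask as given has 2.82 equiv of incoming ligand in its exchanged complexes, which is 1.41 in the units of its b of 1.50, and it holds 83.9 % as complex with three exchanged. The neighbour flask with 0.750 equiv has b = 0.375, which caps the complex with two exchanged at that fraction of the charge, and at 40 h it holds 20.5 % of that complex.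

(The data were computed for substances that don't exist, and the scatter is random.)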